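The earlier runs and the new flask stem from a simulated flask with made-up constants, noise included.

60.3 % of the starting complex charged stands as complex with one exchanged in the maple flask, averaged from 20.0 s to 90.0 s, and I reason from that plateau.

| flask | starting complex | incoming ligand | leaving ligand | remark | time |
|---|---|---|---|---|---|
| maple | 0.71 M | 3 equiv | 2 equiv | the very flask that is asked about, followed so far |  |
| flask | 0.71 M | 3.00 equiv | 2.00 equiv |  | 5.0 min |

maple run (percent of the starting complex charged)

| time / s | complex with one exchanged / % | complex with two exchanged / % |
|---|---|---|
| 10.0 | 59.2 | 25.1 |
| 20.0 | 60.7 | 29.5 |
| 30.0 | 60.2 | 29.8 |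
| 50.0 | 60.4 | 29.2 |
| 60.0 | 60.3 | 29.5 |
| 90.0 | 59.8 | 29.3 |

(readings scatter by 0.3 percentage points)

- equivalents of incoming ligand to starting complex, everything else as given, that leave most complex with one exchanged at 5.0 min
- the amount of complex with one exchanged then, in percent of the starting complex charged
- the amount of complex with one exchanged with the amounts as given

- steps thought possible: starting complex + incoming ligand <-> leaving ligand + complex with one exchanged; complex with one exchanged + incoming ligand <-> leaving ligand + complex with two exchanged; complex with two exchanged -> over-reaction product

Complex with two exchanged averages 29.5 %, so by difference starting complex is 10.3 %, and the plateau gives 12.0. This is Q, the sharing ratio: c(complex with one exchanged) squared over c(starting complex) times c(complex with two exchanged). Dividing one exchange equilibrium by the other cancels both ligands, so I freeze Q, a comproportionation constant, while the charges move. Let w be the square root of c(complex with two exchanged) over c(starting complex). The share of complex with one exchanged among the three complexes is then √Q·w over the sum of 1, √Q·w and w squared. It peaks at w = 1, at 63.4 %.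

But starting complex is not read, and the difference also counts anything lost to over-reaction product. The two read complexes fall by 1.1 percentage points, against a scatter of 0.3 points per reading. Were all of that lost, Q would read 13.5, yet the ceiling would move just to 64.8 %.

A second objection is that 5.0 min is far longer than the plateau's 20.0 s. Carried on, that fall costs 4.7 points, which puts the flask near 57.5 % at the low end.

The forecast says 59 % (56 % to 60.5 %) as charged, and 62 % (59.5 % to 63.5 %) at 1.95 equiv (1.75 equiv to 2.2 equiv), “with slightly less ligand favoured”. My ceiling, which counts no loss, stands above its best value.

The flask gives 58.4 % as charged and 63.1 % at 1.85 equiv, within those ranges. A move of 5 points in the first takes incoming ligand at 0.943 equiv or 3.82 equiv.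

    starting complex + incoming ligand ⇌ leaving ligand + complex with one exchanged (K = 12.0, k = 0.140 M⁻¹ s⁻¹)
    complex with one exchanged + incoming ligand ⇌ leaving ligand + complex with two exchanged (K = 0.890, k = 0.0630 M⁻¹ s⁻¹)
    complex with two exchanged → over-reaction product (k = 5.20 × 10⁻⁴ s⁻¹)

The neighbouring flask with 0.800 equiv of leaving ligand holds, at 5.00 min, 5.78 % starting complex, 35.7 % complex with two exchanged and 5.66 % over-reaction product. So w is 2.49, and the read Q, applied to the complexes remaining, gives 51.5 %. That flask holds 52.8 % complex with one exchanged.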